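**Retrosynthetic overview**

1. Numbering: ring C1 (carbinol), C2, C3, C4 (Me, Cl), C5 (Br), C6; C8 is the exocyclic =CH2 carbon on C1, C9–C10 the CH2CH2 link, C11 the side-chain carbinol. Feature used: the quaternary carbinol C1 carries the ring carbons C6–C5 and the exocyclic carbon C8 on equal footing; if C8 is kept for a while as the CH2 of a second CH2–CH=CH2 group, C1 holds two identical allyl groups beside the C2–C3–C4(Me) arm and only becomes a stereocentre when ring C1–C6 closes at C4=C5.
2. Target 29 ⇐ C8 ketone 27 (methylenation, desilylation) ⇐ bridged bromo ether 26 (BCl3 opening of C4–O; Cl ends cis to the C1 oxygen and trans to Br through a bromonium ion) ⇐ C8 aldehyde 17 + side-chain Grignard reagent 24 (C9–C13, C11 set by CBS reduction).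
3. 17 ⇐ allyl bromo ether 14 (alkene isomerization, ozonolysis) ⇐ cyclohexenol 13 (NBS bromoetherification C1–O–C4, Br at C5, both fixed by C1).
4. 13 ⇐ key disconnection C4=C5: Mo-catalysed enantioselective ring-closing metathesis that desymmetrizes diallyl carbinol silyl ether 10. Two free allyl groups would close on each other to a cyclopentene faster than either closes onto a 1,1-disubstituted alkene, so the C4 arm is reshaped to carry a pent-4-enyl relay that delivers Mo to C4 and also re-opens that cyclopentene.
5. Ring order: carbocycle C1–C6 first (step 5, the only ring of the target); the C1–O–C4 bridge (step 7) is temporary and is reopened in step 16. Precursor 10 comes in four steps from methacrolein, pent-4-enyl Grignard, triethyl orthoacetate and allyl Grignard.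

Key step: step 5

Assumption: the sense of induction of the chiral Mo catalyst cannot be assigned in advance; the (S)-biphenolate is written, and the (R)-ligand is used instead if a first run shows the opposite sense at C1.

**Route**

Step 1
Reactants: 1 methacrolein; 2 pent-4-en-1-ylmagnesium bromide
Product: 3 2-methylocta-1,7-dien-3-ol (racemic)
Conditions: THF, −78 → 0 °C; then H2O
Reagents that add atoms: none
Why: 1,2-Addition of a Grignard reagent to an enal gives the secondary allylic alcohol, whose stereocentre is erased in step 2, so the racemate serves.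

Step 2
Reactants: 3 2-methylocta-1,7-dien-3-ol; 4 triethyl orthoacetate
Product: 6 ethyl (4E)-4-methyldeca-4,9-dienoate, via ketene acetal 5 (not isolated)
Conditions: EtCO2H (cat.), 140 °C, EtOH distilled off
Reagents that add atoms: none
Why: Johnson–Claisen rearrangement: acid-catalysed exchange gives ketene acetal 5, whose chair [3,3] shift builds the C2–C3 link and the trisubstituted C4 alkene that joins the relay chain (its geometry, expected E, does not matter for the relay).

Step 3
Reactants: 6 ethyl (4E)-4-methyldeca-4,9-dienoate; 7 allylmagnesium bromide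
Product: 9 (7E)-4-allyl-7-methyltrideca-1,7,12-trien-4-ol, via ketone 8 (not isolated)
Conditions: 7 (2.5 equiv), Et2O, 0 → 23 °C; then H2O
Reagents that add atoms: none
Why: Double Grignard addition to an ester through ketone 8 gives the tertiary carbinol with two identical allyl groups, so C1 is not yet a stereocentre.

Step 4
Reactants: 9 (7E)-4-allyl-7-methyltrideca-1,7,12-trien-4-ol
Product: 10 {[(7E)-4-allyl-7-methyltrideca-1,7,12-trien-4-yl]oxy}trimethylsilane
Conditions: Me3SiCl, imidazole, DMF, 23 °C
Reagents that add atoms: chlorotrimethylsilane, C[Si](C)(C)Cl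
Why: Silylation of the tertiary alcohol masks the protic group that would destroy the Mo alkylidene in step 5.

Step 5
Reactants: 10 {[(7E)-4-allyl-7-methyltrideca-1,7,12-trien-4-yl]oxy}trimethylsilane
Product: 12 (R)-[(1-allyl-4-methylcyclohex-3-en-1-yl)oxy]trimethylsilane, via achiral cyclopentene 11 (not isolated)
Conditions: Mo(N-2,6-iPr2C6H3)(CHCMe2Ph)[(S)-3,3'-di-tert-butyl-5,5',6,6'-tetramethylbiphenyl-2,2'-diolate] (5–10 mol%), C6H6 (0.05 M), 22 °C, N2 stream
Reagents that add atoms: none
Why: The Mo alkylidene loads at a terminal alkene; when it sits on the pentenyl relay terminus it closes a five-membered ring onto the trisubstituted C4 alkene, expels cyclopentene and is left on C4, and this C4 alkylidene then undergoes [2+2] cycloaddition and cycloreversion with the CH= carbon of one of the two allyl groups on C1 to form C4=C5. The closest known reaction types are the Mo-catalysed enantioselective ring-closing metathesis of prochiral trienes (tertiary ethers included), relay ring-closing metathesis, and the asymmetric ring-opening/ring-closing metathesis of achiral cyclopentenyl tertiary ethers. The carbocycle C1–C6 closes by six-membered ring-closing metathesis between C4 and C5. C1 is the only new stereocentre and is set by the chiral imido–biphenolate Mo centre, which should distinguish the two diastereomeric metallacyclobutanes that place the remaining allyl group and the OSiMe3 group differently on the forming ring. The step needs the cyclohexene to win over closure of the two allyl groups onto each other; that closure is expected to be fast and to give achiral cyclopentene 11, but 11 still carries the relay, so Mo is delivered to C4 again and opens the cyclopentene while closing the cyclohexene, which leads to the same product and releases the second arm as the allyl group.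

Step 6
Reactants: 12 (R)-[(1-allyl-4-methylcyclohex-3-en-1-yl)oxy]trimethylsilane
Product: 13 (R)-1-allyl-4-methylcyclohex-3-en-1-ol
Conditions: citric acid (cat.), MeOH, 23 °C
Reagents that add atoms: none
Why: Acid-catalysed methanolysis cleaves the labile trimethylsilyl ether without touching the alkenes or C1.

Step 7
Reactants: 13 (R)-1-allyl-4-methylcyclohex-3-en-1-ol
Product: 14 (1R,2R,4R)-4-allyl-2-bromo-1-methyl-7-oxabicyclo[2.2.1]heptane
Conditions: NBS, CH2Cl2, 0 °C, dark
Reagents that add atoms: N-bromosuccinimide, O=C1CCC(=O)N1Br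
Why: Bromoetherification: the bromonium ion forms on the more nucleophilic trisubstituted C4=C5 alkene and the C1 hydroxyl, which can only bridge on its own face, opens it at the tertiary C4, so C4–O is cis to C1–O and Br at C5 is anti to the new C–O bond, both dictated by C1.

Step 8
Reactants: 14 (1R,2R,4R)-4-allyl-2-bromo-1-methyl-7-oxabicyclo[2.2.1]heptane
Product: 15 (1R,2R,4S)-2-bromo-1-methyl-4-[(1E)-prop-1-en-1-yl]-7-oxabicyclo[2.2.1]heptane
Conditions: RuHCl(CO)(PPh3)3 (5 mol%), toluene, 90 °C
Reagents that add atoms: none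
Why: Ru–H catalysed alkene isomerization (hydrometalation, β-hydride elimination) moves the terminal double bond to the more stable internal position next to C1; the E/Z ratio is irrelevant for step 9.

Step 9
Reactants: 15 (1R,2R,4S)-2-bromo-1-methyl-4-[(1E)-prop-1-en-1-yl]-7-oxabicyclo[2.2.1]heptane
Product: 17 (1S,3R,4R)-3-bromo-4-methyl-7-oxabicyclo[2.2.1]heptane-1-carbaldehyde, via ozonide 16 (not isolated)
Conditions: O3, CH2Cl2, −78 °C; then PPh3, −78 → 23 °C
Reagents that add atoms: ozone, [O-][O+]=O
Why: Ozonolysis with reductive work-up cleaves the propenyl group to the non-enolizable C8 aldehyde; the bridged ether and the bromide offer no oxidizable site.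

Step 10
Reactants: 18 3-chloropropanoyl chloride
Product: 19 3-chloro-N-methoxy-N-methylpropanamide
Conditions: MeNH(OMe)·HCl, pyridine, CH2Cl2, 0 °C
Reagents that add atoms: N,O-dimethylhydroxylamine hydrochloride, CNOC.Cl
Why: Weinreb amide formation by acylation of the hydroxylamine; pyridine is too weak a base to eliminate HCl from the β-chloro amide.

Step 11
Reactants: 19 3-chloro-N-methoxy-N-methylpropanamide; 20 isopropenylmagnesium bromide
Product: 21 5-chloro-2-methylpent-1-en-3-one
Conditions: THF, −20 → 0 °C; then cold 1 M HCl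
Reagents that add atoms: none
Why: Weinreb ketone synthesis: the chelated tetrahedral adduct stops the alkenyl Grignard addition at the ketone stage, and the acidic quench keeps the released amine from adding to the enone.

Step 12
Reactants: 21 5-chloro-2-methylpent-1-en-3-one
Product: 22 (3R)-5-chloro-2-methylpent-1-en-3-ol
Conditions: (S)-2-methyl-CBS-oxazaborolidine (15 mol%), catecholborane, toluene, −78 °C; then MeOH, aq. NaHCO3
Reagents that add atoms: none
Why: CBS reduction: the oxazaborolidine–borane complex binds the carbonyl anti to the larger isopropenyl group and delivers hydride to one face, which with the (S)-catalyst should set C11 as R, as with aryl and α-substituted alkenyl ketones.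

Step 13
Reactants: 22 (3R)-5-chloro-2-methylpent-1-en-3-ol
Product: 23 tert-butyl{[(3R)-5-chloro-2-methylpent-1-en-3-yl]oxy}dimethylsilane
Conditions: tBuMe2SiCl, imidazole, DMF, 23 °C
Reagents that add atoms: tert-butyldimethylsilyl chloride, CC(C)(C)[Si](C)(C)Cl
Why: Silylation of the secondary allylic alcohol gives an ether meant to outlast Grignard formation and BCl3 at −78 °C.

Step 14
Reactants: 23 tert-butyl{[(3R)-5-chloro-2-methylpent-1-en-3-yl]oxy}dimethylsilane; 17 (1S,3R,4R)-3-bromo-4-methyl-7-oxabicyclo[2.2.1]heptane-1-carbaldehyde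
Product: 25 (4R)-1-[(1S,3R,4R)-3-bromo-4-methyl-7-oxabicyclo[2.2.1]heptan-1-yl]-4-[(tert-butyldimethylsilyl)oxy]-5-methylhex-5-en-1-ol (C8 epimers), via Grignard reagent 24 (not isolated)
Conditions: 23, Mg turnings, I2 (cat.), THF, 60 °C; then 17, THF, −78 → 0 °C; then H2O
Reagents that add atoms: none
Why: Grignard formation from the primary chloride (the silyl ether is γ, so no β-elimination) and 1,2-addition to the non-enolizable aldehyde form C8–C9; the uncontrolled C8 carbinol centre is removed in step 15.

Step 15
Reactants: 25 (4R)-1-[(1S,3R,4R)-3-bromo-4-methyl-7-oxabicyclo[2.2.1]heptan-1-yl]-4-[(tert-butyldimethylsilyl)oxy]-5-methylhex-5-en-1-ol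
Product: 26 (4R)-1-[(1S,3R,4R)-3-bromo-4-methyl-7-oxabicyclo[2.2.1]heptan-1-yl]-4-[(tert-butyldimethylsilyl)oxy]-5-methylhex-5-en-1-one
Conditions: Dess–Martin periodinane, NaHCO3, CH2Cl2, 0 → 23 °C
Reagents that add atoms: none
Why: Dess–Martin oxidation converts both epimeric alcohols to the single C8 ketone under buffered, near-neutral conditions.

Step 16
Reactants: 26 (4R)-1-[(1S,3R,4R)-3-bromo-4-methyl-7-oxabicyclo[2.2.1]heptan-1-yl]-4-[(tert-butyldimethylsilyl)oxy]-5-methylhex-5-en-1-one
Product: 27 (4R)-1-[(1S,3R,4R)-3-bromo-4-chloro-1-hydroxy-4-methylcyclohexyl]-4-[(tert-butyldimethylsilyl)oxy]-5-methylhex-5-en-1-one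
Conditions: BCl3 (1.5 equiv), CH2Cl2, −78 → −40 °C; then aq. NaHCO3
Reagents that add atoms: boron trichloride, ClB(Cl)Cl
Why: Lewis-acid ether cleavage: BCl3 binds the bridging oxygen, the C4–O bond ionizes with participation of the antiperiplanar C5 bromine to a bromonium ion on the face away from oxygen, and chloride opens it at the tertiary C4 from the oxygen face, so Cl should end cis to the C1 hydroxyl and trans to Br (net retention at C4), while the acyl group on C1 disfavours ionization of C1–O.

Step 17
Reactants: 27 (4R)-1-[(1S,3R,4R)-3-bromo-4-chloro-1-hydroxy-4-methylcyclohexyl]-4-[(tert-butyldimethylsilyl)oxy]-5-methylhex-5-en-1-one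
Product: 28 (1S,3R,4R)-3-bromo-1-{(5R)-5-[(tert-butyldimethylsilyl)oxy]-6-methylhepta-1,6-dien-2-yl}-4-chloro-4-methylcyclohexan-1-ol
Conditions: Cp2TiMe2 (3 equiv), toluene–THF, 65 °C, dark
Reagents that add atoms: dimethyltitanocene, [CH3-].[CH3-].[Ti+4].[cH-]1cccc1.[cH-]1cccc1
Why: Petasis methylenation: on heating, Cp2TiMe2 gives Cp2Ti=CH2, which converts the C8 ketone to the 1,1-disubstituted alkene by [2+2] cycloaddition and cycloreversion under non-basic conditions, the excess reagent covering the tertiary hydroxyl as a titanium alkoxide until work-up.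

Step 18
Reactants: 28 (1S,3R,4R)-3-bromo-1-{(5R)-5-[(tert-butyldimethylsilyl)oxy]-6-methylhepta-1,6-dien-2-yl}-4-chloro-4-methylcyclohexan-1-ol
Product: 29 (1S,3R,4R)-3-bromo-4-chloro-1-[(5R)-5-hydroxy-6-methylhepta-1,6-dien-2-yl]-4-methylcyclohexan-1-ol
Conditions: HF·pyridine, pyridine, THF, 0 → 23 °C
Reagents that add atoms: none
Why: Fluoride cleavage of the silyl ether under buffered conditions that should neither eliminate the tertiary chloride nor ionize the allylic alcohols.

**Compound list**

1 | methacrolein (2-methylprop-2-enal) | C=C(C)C=O | starting material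
2 | pent-4-en-1-ylmagnesium bromide | C=CCCC[Mg]Br | starting material
3 | 2-methylocta-1,7-dien-3-ol (racemic) | C=C(C)C(O)CCCC=C | intermediate
4 | triethyl orthoacetate | CCOC(C)(OCC)OCC | starting material
5 | 3-[(1-ethoxyethenyl)oxy]-2-methylocta-1,7-diene (ketene acetal, not isolated) | C=C(OCC)OC(CCCC=C)C(C)=C | intermediate
6 | ethyl (4E)-4-methyldeca-4,9-dienoate | CCOC(=O)CC/C(C)=C/CCCC=C | intermediate
7 | allylmagnesium bromide | C=CC[Mg]Br | starting material
8 | (7E)-7-methyltrideca-1,7,12-trien-4-one (not isolated) | C=CCC(=O)CC/C(C)=C/CCCC=C | intermediate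
9 | (7E)-4-allyl-7-methyltrideca-1,7,12-trien-4-ol | C=CCC(O)(CC=C)CC/C(C)=C/CCCC=C | intermediate
10 | {[(7E)-4-allyl-7-methyltrideca-1,7,12-trien-4-yl]oxy}trimethylsilane | C=CCC(CC=C)(O[Si](C)(C)C)CC/C(C)=C/CCCC=C | intermediate
11 | trimethyl({1-[(3E)-3-methylnona-3,8-dien-1-yl]cyclopent-3-en-1-yl}oxy)silane (achiral, not isolated) | C[Si](C)(C)OC1(CC=CC1)CC/C(C)=C/CCCC=C | intermediate
12 | (R)-[(1-allyl-4-methylcyclohex-3-en-1-yl)oxy]trimethylsilane | C=CC[C@]1(O[Si](C)(C)C)CCC(C)=CC1 | intermediate
13 | (R)-1-allyl-4-methylcyclohex-3-en-1-ol | C=CC[C@]1(O)CCC(C)=CC1 | intermediate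
14 | (1R,2R,4R)-4-allyl-2-bromo-1-methyl-7-oxabicyclo[2.2.1]heptane | C=CC[C@@]12CC[C@@](C)(O1)[C@H](Br)C2 | intermediate
15 | (1R,2R,4S)-2-bromo-1-methyl-4-[(1E)-prop-1-en-1-yl]-7-oxabicyclo[2.2.1]heptane | C/C=C/[C@@]12CC[C@@](C)(O1)[C@H](Br)C2 | intermediate
16 | 3-[(1S,3R,4R)-3-bromo-4-methyl-7-oxabicyclo[2.2.1]heptan-1-yl]-5-methyl-1,2,4-trioxolane (not isolated) | CC1OOC(O1)[C@@]23CC[C@@](C)(O2)[C@H](Br)C3 | intermediate
17 | (1S,3R,4R)-3-bromo-4-methyl-7-oxabicyclo[2.2.1]heptane-1-carbaldehyde | O=C[C@@]12CC[C@@](C)(O1)[C@H](Br)C2 | intermediate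
18 | 3-chloropropanoyl chloride | ClCCC(Cl)=O | starting material
19 | 3-chloro-N-methoxy-N-methylpropanamide | CON(C)C(=O)CCCl | intermediate
20 | isopropenylmagnesium bromide | C=C(C)[Mg]Br | starting material
21 | 5-chloro-2-methylpent-1-en-3-one | C=C(C)C(=O)CCCl | intermediate
22 | (3R)-5-chloro-2-methylpent-1-en-3-ol | C=C(C)[C@H](O)CCCl | intermediate
23 | tert-butyl{[(3R)-5-chloro-2-methylpent-1-en-3-yl]oxy}dimethylsilane | C=C(C)[C@H](O[Si](C)(C)C(C)(C)C)CCCl | intermediate
24 | {(3R)-3-[(tert-butyldimethylsilyl)oxy]-4-methylpent-4-en-1-yl}magnesium chloride (not isolated) | C=C(C)[C@H](O[Si](C)(C)C(C)(C)C)CC[Mg]Cl | intermediate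
25 | (4R)-1-[(1S,3R,4R)-3-bromo-4-methyl-7-oxabicyclo[2.2.1]heptan-1-yl]-4-[(tert-butyldimethylsilyl)oxy]-5-methylhex-5-en-1-ol (C8 epimers) | C=C(C)[C@H](O[Si](C)(C)C(C)(C)C)CCC(O)[C@@]12CC[C@@](C)(O1)[C@H](Br)C2 | intermediate
26 | (4R)-1-[(1S,3R,4R)-3-bromo-4-methyl-7-oxabicyclo[2.2.1]heptan-1-yl]-4-[(tert-butyldimethylsilyl)oxy]-5-methylhex-5-en-1-one | C=C(C)[C@H](O[Si](C)(C)C(C)(C)C)CCC(=O)[C@@]12CC[C@@](C)(O1)[C@H](Br)C2 | intermediate
27 | (4R)-1-[(1S,3R,4R)-3-bromo-4-chloro-1-hydroxy-4-methylcyclohexyl]-4-[(tert-butyldimethylsilyl)oxy]-5-methylhex-5-en-1-one | C=C(C)[C@H](O[Si](C)(C)C(C)(C)C)CCC(=O)[C@]1(O)CC[C@@](C)(Cl)[C@H](Br)C1 | intermediate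
28 | (1S,3R,4R)-3-bromo-1-{(5R)-5-[(tert-butyldimethylsilyl)oxy]-6-methylhepta-1,6-dien-2-yl}-4-chloro-4-methylcyclohexan-1-ol | C=C(C)[C@H](O[Si](C)(C)C(C)(C)C)CCC(=C)[C@]1(O)CC[C@@](C)(Cl)[C@H](Br)C1 | intermediate
29 | (1S,3R,4R)-3-bromo-4-chloro-1-[(5R)-5-hydroxy-6-methylhepta-1,6-dien-2-yl]-4-methylcyclohexan-1-ol | C=C(C)[C@H](O)CCC(=C)[C@]1(O)CC[C@@](C)(Cl)[C@H](Br)C1 | target

**Step count and risks**

Total step count: 18. Longest linear sequence: 14 steps (steps 1–9, then 14–18); side chain 23 takes 4 steps (10–13).

Steps most likely to fail: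

1. Step 5. The relay ring closure onto the trisubstituted C4 alkene may be slow with the bulky diolate catalyst, so that material rests at achiral cyclopentene 11 or sheds its relay by cross-metathesis. The two productive channels (closure onto a free allyl group, ring-opening of 11) may also differ in facial preference, which would erode the enantiomeric purity at C1. Fallback (C1 set by an enantioselective Diels–Alder reaction instead of metathesis): this branch does not leave from a compound of the route; it replaces compounds 1–12, sets out from commercial isoprene and 2-bromoacrolein, and comes back at 13. A chiral oxazaborolidine Lewis acid made from N-tosyl-(S)-tryptophan and butylboronic acid (or its antipode, whichever gives the R adduct) in CH2Cl2 at −78 °C should give (1R)-1-bromo-4-methylcyclohex-3-ene-1-carbaldehyde F1. Reduction with NaBH4 gives [(1R)-1-bromo-4-methylcyclohex-3-en-1-yl]methanol F2, and NaOH closes the epoxide with inversion at C1 to (3S)-6-methyl-1-oxaspiro[2.5]oct-5-ene F3. Vinylmagnesium bromide with CuI (cat.) opens F3 at its CH2 carbon, which leaves the C1–O bond untouched and gives 13.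

2. Step 16. The Lewis acid may ionize the allylic silyl ether or add HCl to the isopropenyl group before the carbonyl-deactivated bridged ether opens, and the C4 cation may lose a proton instead of taking up chloride. Fallback (ether opening before fragment coupling, on a substrate without the side chain): it sets out from 17 and comes back at 27. Pinnick oxidation (NaClO2, NaH2PO4, 2-methylbut-2-ene) gives (1S,3R,4R)-3-bromo-4-methyl-7-oxabicyclo[2.2.1]heptane-1-carboxylic acid F4. Amide coupling with MeNH(OMe)·HCl gives (1S,3R,4R)-3-bromo-N-methoxy-N,4-dimethyl-7-oxabicyclo[2.2.1]heptane-1-carboxamide F5. BCl3, which can now be used at higher temperature, opens the C4–O bond by the same bromonium pathway to (1S,3R,4R)-3-bromo-4-chloro-1-hydroxy-N-methoxy-N,4-dimethylcyclohexane-1-carboxamide F6. Excess Grignard reagent 24 (the first equivalent deprotonates the hydroxyl) then gives ketone 27.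

3. Step 17. The titanium carbene may be consumed by the free tertiary hydroxyl, and HCl may be lost thermally at the temperature needed to generate Cp2Ti=CH2, leaving the hindered ketone unchanged. Fallback (addition–elimination at low temperature instead of a titanium carbene): it sets out from 27 and comes back at 29. Me3SiCH2MgCl with CeCl3 in THF at −78 °C adds to the ketone to give (5R)-2-[(1S,3R,4R)-3-bromo-4-chloro-1-hydroxy-4-methylcyclohexyl]-5-[(tert-butyldimethylsilyl)oxy]-6-methyl-1-(trimethylsilyl)hept-6-en-2-ol F7 (C8 epimers). HF·pyridine then effects the Peterson elimination to the C8 methylene and cleaves the silyl ether in the same operation, giving 29 directly.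

**Further compounds**

F1 | step 5 | (1R)-1-bromo-4-methylcyclohex-3-ene-1-carbaldehyde | O=C[C@@]1(Br)CCC(C)=CC1
F2 | step 5 | [(1R)-1-bromo-4-methylcyclohex-3-en-1-yl]methanol | OC[C@@]1(Br)CCC(C)=CC1
F3 | step 5 | (3S)-6-methyl-1-oxaspiro[2.5]oct-5-ene | C1O[C@]12CCC(C)=CC2
F4 | step 16 | (1S,3R,4R)-3-bromo-4-methyl-7-oxabicyclo[2.2.1]heptane-1-carboxylic acid | OC(=O)[C@@]12CC[C@@](C)(O1)[C@H](Br)C2
F5 | step 16 | (1S,3R,4R)-3-bromo-N-methoxy-N,4-dimethyl-7-oxabicyclo[2.2.1]heptane-1-carboxamide | CON(C)C(=O)[C@@]12CC[C@@](C)(O1)[C@H](Br)C2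
F6 | step 16 | (1S,3R,4R)-3-bromo-4-chloro-1-hydroxy-N-methoxy-N,4-dimethylcyclohexane-1-carboxamide | CON(C)C(=O)[C@]1(O)CC[C@@](C)(Cl)[C@H](Br)C1
F7 | step 17 | (5R)-2-[(1S,3R,4R)-3-bromo-4-chloro-1-hydroxy-4-methylcyclohexyl]-5-[(tert-butyldimethylsilyl)oxy]-6-methyl-1-(trimethylsilyl)hept-6-en-2-ol | C=C(C)[C@H](O[Si](C)(C)C(C)(C)C)CCC(O)(C[Si](C)(C)C)[C@]1(O)CC[C@@](C)(Cl)[C@H](Br)C1
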